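The lactone ring is closed last by forming the C1–C8a bond (isochromanone numbering), the bond between the carbonyl carbon and the benzene ring. The precursor is an acyclic (R)-configured secondary phenyl carbonate whose arene carries iodine at C8a, between the MOM-protected C8 oxygen and the C4a side chain. Iodine–lithium exchange gives a C8a carbanion that attacks the carbonate carbonyl held on O2, so one operation makes the aryl–carbonyl bond and the six-membered lactone; acid then frees the C8 phenol. The step exploits the 1,2,3-substitution of the benzene ring and the C3 oxygen as a tether. The stereocentre comes from (R)-epichlorohydrin, the E-alkene from hydrozirconation.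

Key step: step 5

Remark: isochromanone numbering is used (C1 carbonyl carbon, O2, C3 stereocentre, C4, C4a, C5 to C8, C8a); all numbered starting materials are taken as commercial; cyclopentadienyl rings on zirconium are drawn σ-bonded in SMILES.

Step 1
Reactants: 1 (dec-1-yne); 2 (1-bromo-4-chlorobutane)
Product: 4 (E)-1-chlorotetradec-5-ene, via chlorobis(cyclopentadienyl)[(E)-dec-1-enyl]zirconium 3 (not isolated)
Conditions: Cp2Zr(H)Cl (1.1 equiv), THF, rt; then 2, Pd(acac)2 (2.5 mol%), LiBr (2 equiv), THF/NMP, 55 °C
Reagents that add atoms: none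
Why: Syn-hydrozirconation places zirconium on the terminal carbon and fixes the E geometry, and the alkenylzirconium then couples with the primary C–Br bond (C–Cl adds far more slowly to zerovalent palladium) in a ligand-free Negishi-type alkyl cross-coupling with retention of the alkene geometry.

Step 2
Reactants: 4 ((E)-1-chlorotetradec-5-ene); 5 ((R)-epichlorohydrin)
Product: 8 (R)-2-[(E)-pentadec-6-en-1-yl]oxirane, via (E)-tetradec-5-enylmagnesium chloride 6 (not isolated), via (R,E)-1-chloroheptadec-8-en-2-ol 7 (not isolated)
Conditions: Mg, cat. I2, THF, 50 °C; then 5, CuI (10 mol%), THF, −40 to −20 °C; aqueous quench, then NaOH, THF/H2O, rt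
Reagents that add atoms: none
Why: CuI-catalysed Grignard opening of epichlorohydrin occurs at the epoxide CH2 and not at C–Cl, and hydroxide then closes the new epoxide onto the CH2Cl carbon (epichlorohydrin chain-extension sequence), so the stereocentre is never a reaction site and (R)-5 gives (R)-8; 5-exo radical cyclisation of the hex-5-enyl unit during magnesium insertion should stay a minor path.

Step 3
Reactants: 8 ((R)-2-[(E)-pentadec-6-en-1-yl]oxirane); 9 (1-bromo-3-(methoxymethoxy)benzene)
Product: 11 (R,E)-1-[3-(methoxymethoxy)phenyl]heptadec-8-en-2-ol, via 3-(methoxymethoxy)phenylmagnesium bromide 10 (not isolated)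
Conditions: 9, Mg, THF, rt to 40 °C; then 8, CuI (10 mol%), THF, −30 to 0 °C
Reagents that add atoms: none
Why: CuI-catalysed aryl Grignard opening of a monosubstituted epoxide is an SN2 attack at the unsubstituted carbon, so the carbinol stereocentre is carried over unchanged as R.

Step 4
Reactants: 11 ((R,E)-1-[3-(methoxymethoxy)phenyl]heptadec-8-en-2-ol); 12 (phenyl chloroformate)
Product: 15 (R,E)-1-[2-iodo-3-(methoxymethoxy)phenyl]heptadec-8-en-2-yl phenyl carbonate, via aryllithium alkoxide 13 (not isolated), via iodoarene lithium alkoxide 14 (not isolated)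
Conditions: n-BuLi (2.4 equiv), THF, 0 °C; ICH2CH2I (1.5 equiv), −78 °C; then 12 (1.5 equiv), −78 to 0 °C
Reagents that add atoms: 1,2-diiodoethane, ICCI
Why: After O-deprotonation the second equivalent of butyllithium is directed by both the OMOM group and the side-chain lithium alkoxide to the ring carbon between them (cooperative directed ortho-metalation), 1,2-diiodoethane transfers iodine to that carbon, and the remaining lithium alkoxide is O-acylated by the chloroformate without involving the stereocentre.

Step 5
Reactants: 15 ((R,E)-1-[2-iodo-3-(methoxymethoxy)phenyl]heptadec-8-en-2-yl phenyl carbonate)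
Product: 18 (R)-8-hydroxy-3-[(E)-pentadec-6-en-1-yl]isochroman-1-one, via aryllithium 16 (not isolated), via MOM-protected lactone 17 (not isolated)
Conditions: n-BuLi (1.05 equiv), THF/Et2O/pentane, −100 °C, then −78 °C; then HCl (3 M in MeOH), rt
Reagents that add atoms: none
Why: Iodine–lithium exchange at −100 °C should outrun addition of butyllithium to the carbonate and gives aryllithium 16 at C8a, held by chelation to the neighbouring OMOM oxygen. The carbanion attacks the tethered carbonate carbonyl C1 in a 6-exo-trig acyl substitution (Parham cyclization, the closest known reaction type), which forms the C1–C8a bond and closes the lactone ring (C1, O2, C3, C4, C4a, C8a) in the same event. The tetrahedral alkoxide expels phenoxide, a much better leaving group than the secondary ring alkoxide, so the ring stays closed. No stereocentre is formed, and C3 keeps its R configuration because its C–O bond is never broken. The step needs exchange before carbonyl addition and intramolecular before intermolecular acylation, which the iodide, the low temperature, dilution and the six-membered transition state should secure, while the site of closure is fixed by the position of the iodine. Methanolic HCl then cleaves the MOM acetal and frees the C8 hydroxyl.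

Compound list
1 | dec-1-yne | C#CCCCCCCCC | starting material
2 | 1-bromo-4-chlorobutane | ClCCCCBr | starting material
3 | chlorobis(cyclopentadienyl)[(E)-dec-1-enyl]zirconium | CCCCCCCC/C=C/[Zr](Cl)(C1C=CC=C1)C1C=CC=C1 | intermediate
4 | (E)-1-chlorotetradec-5-ene | ClCCCC/C=C/CCCCCCCC | intermediate
5 | (R)-epichlorohydrin, (R)-2-(chloromethyl)oxirane | ClC[C@H]1CO1 | starting material
6 | (E)-tetradec-5-enylmagnesium chloride | CCCCCCCC/C=C/CCCC[Mg]Cl | intermediate
7 | (R,E)-1-chloroheptadec-8-en-2-ol | ClC[C@H](O)CCCCC/C=C/CCCCCCCC | intermediate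
8 | (R)-2-[(E)-pentadec-6-en-1-yl]oxirane | CCCCCCCC/C=C/CCCCC[C@@H]1CO1 | intermediate
9 | 1-bromo-3-(methoxymethoxy)benzene | COCOc1cccc(Br)c1 | starting material
10 | 3-(methoxymethoxy)phenylmagnesium bromide | COCOc1cccc([Mg]Br)c1 | intermediate
11 | (R,E)-1-[3-(methoxymethoxy)phenyl]heptadec-8-en-2-ol | CCCCCCCC/C=C/CCCCC[C@@H](O)Cc1cccc(OCOC)c1 | intermediate
12 | phenyl chloroformate | O=C(Cl)Oc1ccccc1 | starting material
13 | lithium (R,E)-1-[2-lithio-3-(methoxymethoxy)phenyl]heptadec-8-en-2-olate | CCCCCCCC/C=C/CCCCC[C@@H](O[Li])Cc1cccc(OCOC)c1[Li] | intermediate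
14 | lithium (R,E)-1-[2-iodo-3-(methoxymethoxy)phenyl]heptadec-8-en-2-olate | CCCCCCCC/C=C/CCCCC[C@@H](O[Li])Cc1cccc(OCOC)c1I | intermediate
15 | (R,E)-1-[2-iodo-3-(methoxymethoxy)phenyl]heptadec-8-en-2-yl phenyl carbonate | CCCCCCCC/C=C/CCCCC[C@@H](OC(=O)Oc1ccccc1)Cc1cccc(OCOC)c1I | intermediate
16 | (R,E)-1-[2-lithio-3-(methoxymethoxy)phenyl]heptadec-8-en-2-yl phenyl carbonate | CCCCCCCC/C=C/CCCCC[C@@H](OC(=O)Oc1ccccc1)Cc1cccc(OCOC)c1[Li] | intermediate
17 | (R)-8-(methoxymethoxy)-3-[(E)-pentadec-6-en-1-yl]isochroman-1-one | CCCCCCCC/C=C/CCCCC[C@@H]1Cc2cccc(OCOC)c2C(=O)O1 | intermediate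
18 | (R)-8-hydroxy-3-[(E)-pentadec-6-en-1-yl]isochroman-1-one (3R, 6'E) | CCCCCCCC/C=C/CCCCC[C@@H]1Cc2cccc(O)c2C(=O)O1 | target

Total step count: 5. Longest linear sequence: 5 steps (1 → 4 → 8 → 11 → 15 → 18).

Steps most likely to fail

Step 5. Addition of butyllithium to the phenyl carbonate may compete with iodine–lithium exchange, or the aryllithium may acylate intermolecularly, so that the ring does not close cleanly. The fallback sets out from 11 and replaces the carbonate by a carbonyl group that is inert to alkyllithium. Lithiation and iodination as in step 4, but with aqueous work-up in place of acylation, should give (R,E)-1-[2-iodo-3-(methoxymethoxy)phenyl]heptadec-8-en-2-ol F1. NaH and N,N-diethylcarbamoyl chloride in THF should convert it into (R,E)-1-[2-iodo-3-(methoxymethoxy)phenyl]heptadec-8-en-2-yl N,N-diethylcarbamate F2. With t-BuLi (2 equiv, THF, −78 °C) the same attack of C8a on C1 is expected, followed by transfer of the carbamoyl group from oxygen to carbon, to give (R,E)-N,N-diethyl-2-(2-hydroxyheptadec-8-en-1-yl)-6-(methoxymethoxy)benzamide F3. TsOH·H2O in toluene/MeOH at 80 °C should relactonise F3 and remove the MOM group, which rejoins the route at 18.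

Step 4. Lithiation may occur at the other position ortho to the OMOM group, and O-acylation may be incomplete in the salt-laden one-pot mixture. The fallback sets out from 8 and brings the halogen in with the arene. Iodine–magnesium exchange of commercial 2-bromo-1-iodo-3-methoxybenzene (COc1cccc(I)c1Br) with i-PrMgCl·LiCl in THF at −20 °C should give 2-bromo-3-methoxyphenylmagnesium chloride F4. F4 should open 8 under CuI catalysis to (R,E)-1-(2-bromo-3-methoxyphenyl)heptadec-8-en-2-ol F5. Phenyl chloroformate 12 and pyridine in CH2Cl2 should give (R,E)-1-(2-bromo-3-methoxyphenyl)heptadec-8-en-2-yl phenyl carbonate F6. Bromine–lithium exchange (t-BuLi, THF, −100 °C) should close F6 to (R)-8-methoxy-3-[(E)-pentadec-6-en-1-yl]isochroman-1-one F7. BCl3 in CH2Cl2 (−78 to 0 °C) should cleave the methyl ether that is chelated to the lactone carbonyl without touching the alkene, which rejoins the route at 18.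

Step 1. Oxidative addition of the alkyl bromide may be slow, and β-hydride elimination of the alkylpalladium intermediate may drain the coupling. The fallback sets out from 1 and reverses the polarity of the coupling. Hydrozirconation to 3 as before, followed by I2 in THF at 0 °C, should give (E)-1-iododec-1-ene F8. 4-Chlorobutylmagnesium bromide F9 would be prepared from 2 and Mg in THF below 20 °C. Fe(acac)3-catalysed cross-coupling of F8 with F9 (THF/NMP, 0 °C) is stereoretentive and should rejoin the route at 4.

Further compounds
F1 | step 5 | (R,E)-1-[2-iodo-3-(methoxymethoxy)phenyl]heptadec-8-en-2-ol | CCCCCCCC/C=C/CCCCC[C@@H](O)Cc1cccc(OCOC)c1I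
F2 | step 5 | (R,E)-1-[2-iodo-3-(methoxymethoxy)phenyl]heptadec-8-en-2-yl N,N-diethylcarbamate | CCCCCCCC/C=C/CCCCC[C@@H](OC(=O)N(CC)CC)Cc1cccc(OCOC)c1I
F3 | step 5 | (R,E)-N,N-diethyl-2-(2-hydroxyheptadec-8-en-1-yl)-6-(methoxymethoxy)benzamide | CCCCCCCC/C=C/CCCCC[C@@H](O)Cc1cccc(OCOC)c1C(=O)N(CC)CC
F4 | step 4 | 2-bromo-3-methoxyphenylmagnesium chloride | COc1cccc([Mg]Cl)c1Br
F5 | step 4 | (R,E)-1-(2-bromo-3-methoxyphenyl)heptadec-8-en-2-ol | CCCCCCCC/C=C/CCCCC[C@@H](O)Cc1cccc(OC)c1Br
F6 | step 4 | (R,E)-1-(2-bromo-3-methoxyphenyl)heptadec-8-en-2-yl phenyl carbonate | CCCCCCCC/C=C/CCCCC[C@@H](OC(=O)Oc1ccccc1)Cc1cccc(OC)c1Br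
F7 | step 4 | (R)-8-methoxy-3-[(E)-pentadec-6-en-1-yl]isochroman-1-one | CCCCCCCC/C=C/CCCCC[C@@H]1Cc2cccc(OC)c2C(=O)O1
F8 | step 1 | (E)-1-iododec-1-ene | CCCCCCCC/C=C/I
F9 | step 1 | 4-chlorobutylmagnesium bromide | ClCCCC[Mg]Br
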